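**Retrosynthetic overview**

1. Numbering: ring C1 (C=O), C2 (CH–O-angelate), C3 (CH–side chain), C4 (CH2), C5/C6 (epoxide, CH3 on C6); chain C7 (=CH2), C8 (CH–O-angelate), C9 (CH2), C10 (CH–OH), C11 (CMe2OH). The strategy rests on the contiguous all-cis triad C1–O / C2–O / C3–C7 of the cyclohexane ring beside the C5–C6 epoxide (a former C5=C6 alkene), read as the endo Diels–Alder adduct of a 1-silyloxy-2-methylbutadiene and a (Z)-acylacrylate.
2. Late stage: side-chain diol unmasking ⇐ C1 alcohol oxidation ⇐ double angeloylation at C2–O and C8–O ⇐ C7–C8 bond by Nozaki–Hiyama–Kishi coupling of a C7 enol triflate with a C8–C11 aldehyde from the (S)-malic acid chiral pool.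
3. Middle stage: C7 methyl ketone ⇐ C3 ester; C2–O ⇐ Baeyer–Villiger oxidation of the C2 acetyl (retention); epoxide ⇐ C1–OH-directed epoxidation of C5=C6.
4. Ring order: the cyclohexene first, by the [4+2] cycloaddition forming C1–C2 and C3–C4; then the oxirane; the only other ring is the temporary dioxolane on the side chain.

Key step: step 4

Assumption 1: (S)-α-hydroxy-γ-butyrolactone is taken as a purchased chiral-pool material (it is the two-step reduction product of (S)-malic acid), so the C10 configuration is bought, not made.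
Assumption 2: step 4 is written for whichever antipode of the boron catalyst furnishes 7 as drawn. The (R)-antipode of the chromium ligand (step 16) is taken as the matched one; if the sense of induction proved opposite, the mirror-image ligand would be used and nothing else would change.

**Route**

Step 1
Reactants: 1 (E)-2-methylbut-2-enal
Product: 2 (E)-1-[(tert-butyldimethylsilyl)oxy]-2-methylbuta-1,3-diene
Conditions: TBSOTf, Et3N, Et2O, 0 °C to rt
Reagents that add atoms: tert-butyldimethylsilyl triflate, CC(C)(C)[Si](C)(C)OS(=O)(=O)C(F)(F)F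
Why: dienol silyl ether formation (O-silylation of the enal, then γ-deprotonation of the silyloxocarbenium ion) should give the (E)-diene because the enal reacts from its s-trans conformation.

Step 2
Reactants: 3 2-methylfuran
Product: 5 (Z)-4-oxopent-2-enoic acid, via (Z)-4-oxopent-2-enal 4 (not isolated)
Conditions: NaClO2, NaH2PO4, t-BuOH/H2O, 0 °C to rt
Reagents that add atoms: sodium chlorite, [Na+].[O-]Cl=O; water, O
Why: oxidative furan ring opening followed by Pinnick-type chlorite oxidation of the liberated aldehyde should give the cis keto acid (stored as its ring-closed lactol tautomer), the (Z)-alkene being inherited from the furan ring.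

Step 3
Reactants: 5 (Z)-4-oxopent-2-enoic acid
Product: 6 methyl (Z)-4-oxopent-2-enoate
Conditions: MeI, KHCO3, DMF, 0 °C to rt, dark
Reagents that add atoms: iodomethane, CI
Why: SN2 O-alkylation of the ring-opened keto carboxylate gives the normal ester rather than the pseudo-ester, and the (Z)-geometry should survive when light and nucleophilic amines are excluded.

Step 4
Reactants: 2 (E)-1-[(tert-butyldimethylsilyl)oxy]-2-methylbuta-1,3-diene; 6 methyl (Z)-4-oxopent-2-enoate
Product: 7 methyl (1S,5S,6S)-6-acetyl-5-[(tert-butyldimethylsilyl)oxy]-4-methylcyclohex-3-ene-1-carboxylate (all-cis; target numbering C1-OTBS, C2-acetyl, C3-CO2Me)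
Conditions: 3,3-diphenyl-1-(o-tolyl)tetrahydro-1H,3H-pyrrolo[1,2-c][1,3,2]oxazaborole (20 mol%, the enantiomer being chosen to give the 1S,5S,6S adduct) activated with HNTf2 (18 mol%), CH2Cl2, −78 to −40 °C
Reagents that add atoms: none
Why: Lewis-acid-accelerated normal-demand Diels–Alder cycloaddition, concerted but asynchronous, whose closest precedents are endo additions of (E)-1-silyloxydienes to cis-β-acylacrylates and oxazaborolidinium-catalysed additions of silyloxydienes to enones. The six-membered carbocycle closes by an intermolecular suprafacial [4+2] union in which the C3–C4 bond (diene CH2 terminus to the ester-bearing carbon) leads and the C1–C2 bond (silyloxy terminus to the acetyl-bearing carbon) follows. Regiochemistry is expected from binding of the cationic boron to the more basic ketone oxygen, which puts the largest LUMO coefficient on the ester-bearing carbon, matched with the largest HOMO coefficient at the unsubstituted diene terminus. The cis C2/C3 relation is the (Z)-alkene geometry carried through, and C1 falls cis to both because the (E)-silyloxy group points outward while the two acyl groups sit endo. The absolute configuration must come from the chiral boron pocket shielding one face of the bound enone, which is the least secured element because a (Z)-enone prefers an s-cis conformation. The step therefore needs regio-, endo- and facial selectivity together; the first two are secured by the ketone-bound Lewis acid and the diene geometry, the third by the catalyst.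

Step 5
Reactants: 7 all-cis silyloxy keto ester
Product: 8 methyl (1S,5S,6S)-6-acetyl-5-hydroxy-4-methylcyclohex-3-ene-1-carboxylate
Conditions: HF·pyridine, pyridine, THF, 0 °C
Reagents that add atoms: none
Why: acidic fluoride desilylation of the allylic silyl ether; the non-basic medium should avoid β-elimination, retro-aldol cleavage and C2 epimerisation of the β-oxy ketone.

Step 6
Reactants: 8 allylic alcohol
Product: 9 syn-epoxy alcohol (epoxide oxygen, C1-OH, C2-acetyl and C3-CO2Me on one ring face)
Conditions: VO(acac)2 (5 mol%), t-BuOOH (decane), CH2Cl2, 0 °C to rt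
Reagents that add atoms: tert-butyl hydroperoxide, CC(C)(C)OO
Why: hydroxyl-directed epoxidation, in which the vanadium alkoxide–peroxide complex delivers oxygen to C5=C6 from the face of the C1 hydroxyl, sets C5 and C6 with the epoxide cis to the three ring substituents despite that face being the more hindered one.

Step 7
Reactants: 9 syn-epoxy alcohol
Product: 10 C1 tert-butyldimethylsilyl ether of 9
Conditions: TBSOTf, 2,6-lutidine, CH2Cl2, −78 °C
Reagents that add atoms: tert-butyldimethylsilyl triflate, CC(C)(C)[Si](C)(C)OS(=O)(=O)C(F)(F)F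
Why: silylation of the hindered secondary alcohol with the silyl triflate re-masks C1–O, so that C1 and C2 oxygens stay differentiated once the C2 oxygen appears.

Step 8
Reactants: 10 silyl-protected epoxy keto ester
Product: 11 C2 acetate (all-cis)
Conditions: (CF3CO)2O, urea·H2O2, Na2HPO4, CH2Cl2, 0 °C
Reagents that add atoms: urea–hydrogen peroxide, OO.NC(N)=O (the peroxy oxygen is delivered as trifluoroperacetic acid, OOC(=O)C(F)(F)F, formed in the flask)
Why: Baeyer–Villiger oxidation in which the secondary ring carbon C2 migrates in preference to methyl and with retention, so the acetyl becomes the C2 acetate on the same face; the phosphate buffer protects epoxide and silyl ether.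

Step 9
Reactants: 11 C2 acetate
Product: 13 C2-hydroxy N-methoxy-N-methylamide, via C2-hydroxy methyl ester 12 (not isolated)
Conditions: MeNH(OMe)·HCl, i-PrMgCl (2 equiv per amine salt, premixed), THF, −20 to 0 °C
Reagents that add atoms: N,O-dimethylhydroxylamine hydrochloride, CNOC.Cl
Why: ester aminolysis by the magnesium amide cleaves the unhindered acetate first and then converts the methyl ester into the N-methoxy-N-methylamide; the weakly basic amide should leave C3 and the silyl ether untouched.

Step 10
Reactants: 13 C2-hydroxy amide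
Product: 14 C2 triethylsilyl ether of 13
Conditions: TESOTf, 2,6-lutidine, CH2Cl2, −78 °C
Reagents that add atoms: triethylsilyl triflate, CC[Si](CC)(CC)OS(=O)(=O)C(F)(F)F
Why: silylation gives a C2 protecting group more labile than the C1 silyl ether and removes the free β-hydroxyl before a ketone is made, which forestalls retro-aldol cleavage.

Step 11
Reactants: 14 bis-silylated amide
Product: 15 C7 methyl ketone (C3-acetyl; C1-OTBS, C2-OTES, 5,6-epoxide)
Conditions: MeMgBr, THF, −40 to 0 °C
Reagents that add atoms: methylmagnesium bromide, C[Mg]Br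
Why: Weinreb ketone synthesis, in which the chelated tetrahedral adduct holds until work-up so that addition stops at the ketone; the trisubstituted epoxide should be inert at this temperature.

Step 12
Reactants: 15 C7 methyl ketone
Product: 17 C7 enol triflate, via potassium C7 enolate 16 (not isolated)
Conditions: KN(SiMe3)2, THF, −78 °C; then PhNTf2, −78 to −20 °C
Reagents that add atoms: N-phenylbis(trifluoromethanesulfonimide), FC(F)(F)S(=O)(=O)N(c1ccccc1)S(=O)(=O)C(F)(F)F; potassium bis(trimethylsilyl)amide, C[Si](C)(C)[N-][Si](C)(C)C.[K+] (potassium in 16 only)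
Why: kinetic deprotonation at the methyl group and O-sulfonylation of the enolate give the 1,1-disubstituted enol triflate without enolising towards C3, so C3 is kept and the C2 silyloxy group is not eliminated.

Step 13
Reactants: 18 (S)-3-hydroxydihydrofuran-2(3H)-one
Product: 19 (S)-4-methylpentane-1,3,4-triol
Conditions: MeMgBr (4 equiv), THF, 0 °C to rt
Reagents that add atoms: methylmagnesium bromide, C[Mg]Br
Why: double Grignard addition to the lactone carbonyl (after deprotonation of the hydroxyl) opens the ring to the tertiary carbinol C11 without touching the stereocentre that becomes C10.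

Step 14
Reactants: 19 (S)-4-methylpentane-1,3,4-triol
Product: 20 2-[(4S)-2,2,5,5-tetramethyl-1,3-dioxolan-4-yl]ethan-1-ol
Conditions: 2,2-dimethoxypropane, PPTS (cat.), acetone, rt
Reagents that add atoms: 2,2-dimethoxypropane, COC(C)(C)OC
Why: acetonide formation under equilibrating conditions is expected to favour the five-membered dioxolane on the vicinal secondary/tertiary diol over the 1,3-dioxane, leaving the primary hydroxyl free.

Step 15
Reactants: 20 dioxolane alcohol
Product: 21 2-[(4S)-2,2,5,5-tetramethyl-1,3-dioxolan-4-yl]acetaldehyde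
Conditions: DMP, NaHCO3, CH2Cl2, 0 °C to rt
Reagents that add atoms: none
Why: Dess–Martin oxidation under buffered, non-basic conditions should give the β-alkoxy aldehyde without β-elimination.

Step 16
Reactants: 17 C7 enol triflate; 21 dioxolane aldehyde
Product: 22 (8S)-allylic alcohol (C3–C7(=CH2)–C8H(OH)–C9H2–dioxolane; C1-OTBS, C2-OTES)
Conditions: CrCl2, NiCl2 (cat.), (R)-N-[2-(4-isopropyl-4,5-dihydrooxazol-2-yl)-6-methylphenyl]methanesulfonamide, Et3N, THF, rt
Reagents that add atoms: none
Why: Nozaki–Hiyama–Kishi coupling, in which zerovalent nickel inserts into the enol triflate and transmetalation gives an alkenylchromium species that adds only to the aldehyde; the 8S carbinol (1,3-anti to the C10 oxygen) is the product favoured by the β-alkoxy group, and the chiral sulfonamide ligand on chromium is chosen to reinforce that bias.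

Step 17
Reactants: 22 (8S)-allylic alcohol
Product: 23 C2,C8-diol (C1-OTBS and acetonide retained)
Conditions: HF·pyridine, pyridine, THF, 0 °C
Reagents that add atoms: none
Why: selective fluoride-mediated cleavage of the triethylsilyl ether, which is far more labile than the hindered C1 tert-butyldimethylsilyl ether; the buffered medium spares epoxide and acetonide.

Step 18
Reactants: 23 C2,C8-diol; 24 angelic acid ((Z)-2-methylbut-2-enoic acid)
Product: 26 C2,C8-bis-angelate, via angelic 2,4,6-trichlorobenzoic anhydride 25 (not isolated)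
Conditions: 2,4,6-trichlorobenzoyl chloride, Et3N, toluene, rt; then 23, 75 °C
Reagents that add atoms: 2,4,6-trichlorobenzoyl chloride, O=C(Cl)c1c(Cl)cc(Cl)cc1Cl (its atoms are in 25 only)
Why: Yamaguchi esterification through the mixed anhydride, run without a nucleophilic catalyst so that the (Z)-geometry of the acyl group is kept, should acylate both secondary hydroxyls at the angeloyl carbonyl.

Step 19
Reactants: 26 C2,C8-bis-angelate
Product: 27 C1 alcohol
Conditions: HF·pyridine, pyridine, THF, 0 °C to rt
Reagents that add atoms: none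
Why: fluoride desilylation of the hindered secondary silyl ether; the mildly acidic medium should spare acetonide, epoxide and angelates and suppress 1,2-acyl migration from C2–O to C1–O.

Step 20
Reactants: 27 C1 alcohol
Product: 28 C1 ketone (side-chain acetonide of the target)
Conditions: DMP, NaHCO3, CH2Cl2, rt
Reagents that add atoms: none
Why: Dess–Martin oxidation of the only free hydroxyl gives the α,β-epoxy ketone under neutral conditions that should not epimerise C2.

Step 21
Reactants: 28 C1 ketone acetonide
Product: 29 CNP0127352.2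
Conditions: AcOH/H2O (4:1), 40 °C
Reagents that add atoms: none
Why: acid-catalysed acetal hydrolysis frees the C10/C11 diol; an α,β-epoxy ketone and hindered conjugated esters should tolerate weak aqueous acid.

**Compound list**

1 | (E)-2-methylbut-2-enal | C/C=C(\C)C=O | starting material
2 | (E)-1-[(tert-butyldimethylsilyl)oxy]-2-methylbuta-1,3-diene | C=C/C(C)=C/O[Si](C)(C)C(C)(C)C | intermediate
3 | 2-methylfuran | Cc1ccco1 | starting material
4 | (Z)-4-oxopent-2-enal | CC(=O)/C=C\C=O | intermediate
5 | (Z)-4-oxopent-2-enoic acid (in equilibrium with 5-hydroxy-5-methylfuran-2(5H)-one) | CC(=O)/C=C\C(=O)O | intermediate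
6 | methyl (Z)-4-oxopent-2-enoate | COC(=O)/C=C\C(C)=O | intermediate
7 | methyl (1S,5S,6S)-6-acetyl-5-[(tert-butyldimethylsilyl)oxy]-4-methylcyclohex-3-ene-1-carboxylate | COC(=O)[C@H]1CC=C(C)[C@@H](O[Si](C)(C)C(C)(C)C)[C@H]1C(C)=O | intermediate
8 | methyl (1S,5S,6S)-6-acetyl-5-hydroxy-4-methylcyclohex-3-ene-1-carboxylate | COC(=O)[C@H]1CC=C(C)[C@@H](O)[C@H]1C(C)=O | intermediate
9 | methyl 4-acetyl-5-hydroxy-6-methyl-7-oxabicyclo[4.1.0]heptane-3-carboxylate, epoxide O, OH, acetyl and CO2Me all on one face, configuration of 8 retained | COC(=O)[C@H]1C[C@H]2O[C@@]2(C)[C@@H](O)[C@H]1C(C)=O | intermediate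
10 | methyl 4-acetyl-5-[(tert-butyldimethylsilyl)oxy]-6-methyl-7-oxabicyclo[4.1.0]heptane-3-carboxylate, all-cis as 9 | COC(=O)[C@H]1C[C@H]2O[C@@]2(C)[C@@H](O[Si](C)(C)C(C)(C)C)[C@H]1C(C)=O | intermediate
11 | methyl 4-acetoxy-5-[(tert-butyldimethylsilyl)oxy]-6-methyl-7-oxabicyclo[4.1.0]heptane-3-carboxylate, all-cis | COC(=O)[C@H]1C[C@H]2O[C@@]2(C)[C@@H](O[Si](C)(C)C(C)(C)C)[C@H]1OC(C)=O | intermediate
12 | methyl 5-[(tert-butyldimethylsilyl)oxy]-4-hydroxy-6-methyl-7-oxabicyclo[4.1.0]heptane-3-carboxylate, all-cis (formed as its magnesium alkoxide) | COC(=O)[C@H]1C[C@H]2O[C@@]2(C)[C@@H](O[Si](C)(C)C(C)(C)C)[C@H]1O | intermediate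
13 | 5-[(tert-butyldimethylsilyl)oxy]-4-hydroxy-N-methoxy-N,6-dimethyl-7-oxabicyclo[4.1.0]heptane-3-carboxamide, all-cis | CON(C)C(=O)[C@H]1C[C@H]2O[C@@]2(C)[C@@H](O[Si](C)(C)C(C)(C)C)[C@H]1O | intermediate
14 | 5-[(tert-butyldimethylsilyl)oxy]-N-methoxy-N,6-dimethyl-4-[(triethylsilyl)oxy]-7-oxabicyclo[4.1.0]heptane-3-carboxamide, all-cis | CON(C)C(=O)[C@H]1C[C@H]2O[C@@]2(C)[C@@H](O[Si](C)(C)C(C)(C)C)[C@H]1O[Si](CC)(CC)CC | intermediate
15 | 1-{5-[(tert-butyldimethylsilyl)oxy]-6-methyl-4-[(triethylsilyl)oxy]-7-oxabicyclo[4.1.0]heptan-3-yl}ethan-1-one, all-cis | CC(=O)[C@H]1C[C@H]2O[C@@]2(C)[C@@H](O[Si](C)(C)C(C)(C)C)[C@H]1O[Si](CC)(CC)CC | intermediate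
16 | potassium enolate of 15 (potassium 1-substituted ethen-1-olate) | [K+].[O-]C(=C)[C@H]1C[C@H]2O[C@@]2(C)[C@@H](O[Si](C)(C)C(C)(C)C)[C@H]1O[Si](CC)(CC)CC | intermediate
17 | 1-{5-[(tert-butyldimethylsilyl)oxy]-6-methyl-4-[(triethylsilyl)oxy]-7-oxabicyclo[4.1.0]heptan-3-yl}ethenyl trifluoromethanesulfonate, all-cis | C=C(OS(=O)(=O)C(F)(F)F)[C@H]1C[C@H]2O[C@@]2(C)[C@@H](O[Si](C)(C)C(C)(C)C)[C@H]1O[Si](CC)(CC)CC | intermediate
18 | (S)-3-hydroxydihydrofuran-2(3H)-one ((S)-α-hydroxy-γ-butyrolactone) | O=C1OCC[C@@H]1O | starting material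
19 | (S)-4-methylpentane-1,3,4-triol | OCC[C@H](O)C(C)(C)O | intermediate
20 | 2-[(4S)-2,2,5,5-tetramethyl-1,3-dioxolan-4-yl]ethan-1-ol | OCC[C@@H]1OC(C)(C)OC1(C)C | intermediate
21 | 2-[(4S)-2,2,5,5-tetramethyl-1,3-dioxolan-4-yl]acetaldehyde | O=CC[C@@H]1OC(C)(C)OC1(C)C | intermediate
22 | (8S)-allylic alcohol: ring of 17 bearing at C3 the chain C7(=CH2)–C8H(OH)–CH2–[(4S)-2,2,5,5-tetramethyl-1,3-dioxolan-4-yl]; C1-OTBS, C2-OTES | C=C([C@@H](O)C[C@@H]1OC(C)(C)OC1(C)C)[C@H]1C[C@H]2O[C@@]2(C)[C@@H](O[Si](C)(C)C(C)(C)C)[C@H]1O[Si](CC)(CC)CC | intermediate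
23 | C2,C8-diol: 22 without the triethylsilyl group | C=C([C@@H](O)C[C@@H]1OC(C)(C)OC1(C)C)[C@H]1C[C@H]2O[C@@]2(C)[C@@H](O[Si](C)(C)C(C)(C)C)[C@H]1O | intermediate
24 | angelic acid, (Z)-2-methylbut-2-enoic acid | C/C=C(/C)C(=O)O | starting material
25 | (Z)-2-methylbut-2-enoic 2,4,6-trichlorobenzoic anhydride | C/C=C(/C)C(=O)OC(=O)c1c(Cl)cc(Cl)cc1Cl | intermediate
26 | C2,C8-bis[(Z)-2-methylbut-2-enoate] of 23; C1-OTBS, side-chain acetonide | C=C([C@H](C[C@@H]1OC(C)(C)OC1(C)C)OC(=O)/C(C)=C\C)[C@H]1C[C@H]2O[C@@]2(C)[C@@H](O[Si](C)(C)C(C)(C)C)[C@H]1OC(=O)/C(C)=C\C | intermediate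
27 | C1 alcohol: 26 without the tert-butyldimethylsilyl group | C=C([C@H](C[C@@H]1OC(C)(C)OC1(C)C)OC(=O)/C(C)=C\C)[C@H]1C[C@H]2O[C@@]2(C)[C@@H](O)[C@H]1OC(=O)/C(C)=C\C | intermediate
28 | C1 ketone: C10,C11-acetonide of the target | C=C([C@H](C[C@@H]1OC(C)(C)OC1(C)C)OC(=O)/C(C)=C\C)[C@H]1C[C@H]2O[C@@]2(C)C(=O)[C@H]1OC(=O)/C(C)=C\C | intermediate
29 | CNP0127352.2: (1R,3S,4R,6R)-4-[(3S,5S)-5,6-dihydroxy-6-methyl-3-{[(2Z)-2-methylbut-2-enoyl]oxy}hept-1-en-2-yl]-1-methyl-2-oxo-7-oxabicyclo[4.1.0]heptan-3-yl (2Z)-2-methylbut-2-enoate | C=C([C@H](C[C@H](O)C(C)(C)O)OC(=O)/C(C)=C\C)[C@H]1C[C@H]2O[C@@]2(C)C(=O)[C@H]1OC(=O)/C(C)=C\C | target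

**Step count and risks**

Total steps: 21. Longest linear sequence: 17 steps (2-methylfuran 3 to 29 through steps 2–12 and 16–21); the side-chain aldehyde takes 3 steps (13–15) and the diene 1 step.

Steps most likely to fail:

Step 4. The danger is insufficient enantiofacial discrimination, since the (Z)-enone prefers an s-cis conformation for which the usual catalyst model is not secured. Regiochemistry could also leak if the ester rather than the ketone is activated, and the acidic catalyst could desilylate the diene or divert it into conjugate addition. Fallback: setting out from 2 and 6, the cycloaddition is run without catalyst in toluene at 40–60 °C, where the ketone still directs regiochemistry and the endo rule still gives the all-cis relation. This should give the racemic all-cis adduct F1, which is resolved by preparative chromatography on a chiral stationary phase. The route is rejoined at 7.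

Step 16. The danger is poor facial selectivity at the aldehyde, giving a C8 epimer mixture, together with slow coupling of the hindered enol triflate. Fallback: setting out from 17 and 21, the coupling is run without ligand (CrCl2, NiCl2 cat., DMF), which should give 22 together with its C8 epimer F2. The mixture is oxidised with DMP to the C8 enone F3. Corey–Bakshi–Shibata reduction with (R)-1-methyl-3,3-diphenyltetrahydro-1H,3H-pyrrolo[1,2-c][1,3,2]oxazaborole and catecholborane at −78 °C, with the alkenyl group as the large substituent, should then set 8S. The route is rejoined at 22.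

Step 18. The danger is incomplete acylation of two hindered secondary hydroxyls and isomerisation of the angeloyl group to tigloyl under heating with amine. Fallback: setting out from 23, both hydroxyls are esterified with 2-[bis(2,2,2-trifluoroethoxy)phosphoryl]propanoic acid (DCC, DMAP, CH2Cl2) to give the bis-phosphonate F4. A double Still–Gennari olefination with acetaldehyde (KN(SiMe3)2, 18-crown-6, THF, −78 °C) then builds both (Z)-2-methylbut-2-enoates in place. The route is rejoined at 26.

**Further compounds**

F1 | step 4 | racemic all-cis adduct (7 together with its mirror image) | COC(=O)[C@H]1CC=C(C)[C@@H](O[Si](C)(C)C(C)(C)C)[C@H]1C(C)=O.COC(=O)[C@@H]1CC=C(C)[C@H](O[Si](C)(C)C(C)(C)C)[C@@H]1C(C)=O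
F2 | step 16 | C8 epimer (8R) of 22 | C=C([C@H](O)C[C@@H]1OC(C)(C)OC1(C)C)[C@H]1C[C@H]2O[C@@]2(C)[C@@H](O[Si](C)(C)C(C)(C)C)[C@H]1O[Si](CC)(CC)CC
F3 | step 16 | C8 enone derived from 22 | C=C(C(=O)C[C@@H]1OC(C)(C)OC1(C)C)[C@H]1C[C@H]2O[C@@]2(C)[C@@H](O[Si](C)(C)C(C)(C)C)[C@H]1O[Si](CC)(CC)CC
F4 | step 18 | C2,C8-bis{2-[bis(2,2,2-trifluoroethoxy)phosphoryl]propanoate} of 23 | C=C([C@H](C[C@@H]1OC(C)(C)OC1(C)C)OC(=O)C(C)P(=O)(OCC(F)(F)F)OCC(F)(F)F)[C@H]1C[C@H]2O[C@@]2(C)[C@@H](O[Si](C)(C)C(C)(C)C)[C@H]1OC(=O)C(C)P(=O)(OCC(F)(F)F)OCC(F)(F)F
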